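Divide a charge in mM by a rate in mM per hour and you get hours, so a flask has a time constant even with no mechanism written down.

| flask | J | E | X | time |
|---|---|---|---|---|
| oak | 120 mM | 144 mM | 0.600 mM |  |
| birch | 48.0 mM | 72.0 mM | 0.600 mM |  |
| ash | 120 mM | 144 mM | 0.900 mM |  |
| larch | 120 mM | 220 mM | 0.600 mM |  |
| maple | 40.0 mM | 144 mM | 0.600 mM | 12 h |

| run | time / h | [Z] / mM |
|---|---|---|
| oak run | 0.48 | 1.6 |
| oak run | 1.1 | 3.4 |
| oak run | 2.4 | 9.5 |
| oak run | 5.4 | 22.7 |
| oak run | 12 | 46.9 |
| birch run | 0.48 | 0.7 |
| birch run | 1.1 | 1.0 |
| birch run | 2.4 | 3.6 |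
| birch run | 5.4 | 7.3 |
| birch run | 12 | 15.1 |
| ash run | 0.48 | 3.0 |
| ash run | 1.1 | 7.2 |
| ash run | 2.4 | 13.2 |
| ash run | 5.4 | 30.3 |
| ash run | 12 | 58.8 |
| larch run | 0.48 | 3.1 |
| larch run | 1.1 | 5.9 |
| larch run | 2.4 | 13.2 |
| larch run | 5.4 | 35.7 |
| larch run | 12 | 61.1 |

(readings scatter by 1 mM)

- Overall: J + E -> Z, with X as catalyst.
- Constant volume, constant temperature.
- An order is taken over about fifteen percent of the charge, up and down.

- order of the initial rate in [X], near the charge of the oak run, the rate being that where two percent of its J are Z
- order of the initial rate in [J], near the charge of the oak run, the rate being that where two percent of its J are Z (one fixed amount of Z, the same in the runs compared)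
- Z in the maple run at 12 h, as a share of the J charged

How fast does a flask start? The oak run's mean rate up to 5.4 h reads 4.20 mM h⁻¹, and I take that reading as its starting rate.

What does that rate follow? Readings at the same time, ash against oak, give an order of 0.712 in cX, and larch against oak gives 1.07 in cE. The birch run lowers both cJ and cE, so taking out the share of cE leaves my reading of the order in cJ: 0.430.

How far does the maple run get? Scaling oak's rate by that order gives maple a starting rate of 2.62 mM h⁻¹. Its J charge over this rate is 15.3 h, the fill time: the time to convert the charge if the starting rate held.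

Now solve both ends. At order zero in J, with the other factors held, the share made is a ramp, and 12 h over the fill time gives 78.6%. In maple, J is the limiting reagent, and at order one, the pseudo-first-order end, the share is a first-order lag reaching 54.4%. Integrating with the order 0.430 joins the two, and I commit to 64.8%.

The forecast says 0.97 in cX, higher than my reading of 0.712, 0.42 in cJ and 55% for maple, which is 9.8 percentage points lower than my share, and adds: “Possible catalyst decay or product inhibition argues for caution”.

The simulation gives 0.89 in cX, 0.30 in cJ and 47.8% for maple.

    X + J → Lx + G (303.8 M⁻¹ h⁻¹)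
    Lx + E → Z + X (46.08 M⁻¹ h⁻¹)
    Z + E → L (0.5364 M⁻¹ h⁻¹)
    J + E + Z → 2 Z (14.65 M⁻² h⁻¹)

That share in the maple run at 12 h is lower than the first-order end of 54.4%, reckoned with the fill time of 15.3 h. The step Z + E → L takes Z away as it forms: the maple run without that step gives 73.8%, which is higher than 54.4% and lower than 78.6%. The birch run's fill time reads 35.5 h, which puts half of its J at 24.6 h on the first-order end, and the birch run gets there at 23.8 h.

The runs are calculated on assumed constants; noise was put on by code.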